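Ring A (C3a–C4–C5–C6–C7–C7a, the carbocycle of the non-bridged butenolide unit) is a masked 2-acylcyclohexanone: C7a carries the lactone carbonyl, C3a the acyl-level carbon C3. It is therefore not built as a six-membered ring but grown from a cis-fused cyclopentanone by insertion of 1-diazohexan-2-one, which places C3a, with the whole pentanoyl chain, between C7a and C4. The cyclopentanone stems from an enantioselective Diels–Alder reaction; a second Diels–Alder reaction of the derived silyloxydiene with a bromoynone builds the bicyclo[2.2.2]octene anti to ring A, and one double carbonylative lactonisation closes both (Z)-butylidene butenolides.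

Key step: step 5

Locants: phthalide numbering is used for all compounds; each atom carries the locant it has in 20. Unprimed locants belong to the unit with ring A (C1 lactone carbonyl, C3 butylidene-bearing carbon), primed locants to the bridged unit. The units are joined by C6–C7′ and C7–C4′. TIPS = triisopropylsilyl, TBS = tert-butyldimethylsilyl, Tf = trifluoromethanesulfonyl.

Assumption: the (S)-oxazaborolidine–AlBr3 catalyst of step 2 is taken to expose the enone face that gives (3aR,7aS)-4; if the opposite sense is found, the (R)-catalyst is used with no other change.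

Step 1
Reactants: 1 but-3-en-2-one (methyl vinyl ketone)
Product: 2 2-(triisopropylsilyloxy)buta-1,3-diene
Conditions: TIPSOTf, Et3N, CH2Cl2, 0 °C → rt
Reagents that add atoms: triisopropylsilyl trifluoromethanesulfonate, CC(C)[Si](C(C)C)(C(C)C)OS(=O)(=O)C(F)(F)F
Why: Soft enolisation (silyl dienol ether formation): O-silylation of the enone and removal of a methyl proton by Et3N give the cross-conjugated 2-silyloxydiene; no stereocentre is formed.

Step 2
Reactants: 2 2-(triisopropylsilyloxy)buta-1,3-diene; 3 cyclopent-2-en-1-one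
Product: 4 (3aR,7aS)-5-(triisopropylsilyloxy)-2,3,3a,4,7,7a-hexahydro-1H-inden-1-one
Conditions: (S)-3,3-diphenyl-1-(2-methylphenyl)tetrahydro-1H,3H-pyrrolo[1,2-c][1,3,2]oxazaborole (10 mol %), AlBr3 (8 mol %), CH2Cl2, −78 → −40 °C
Reagents that add atoms: none
Why: Enantioselective Diels–Alder reaction: the chiral boron Lewis acid binds the enone carbonyl and leaves one face open, the 2-silyloxy group steers the "para" orientation so that the silyloxy carbon (future C6′) lies 1,4 to C7, and suprafacial addition gives the cis fusion at C6 and C7 with the absolute sense fixed by the catalyst.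

Step 3
Reactants: 4 (3aR,7aS)-5-(triisopropylsilyloxy)-2,3,3a,4,7,7a-hexahydro-1H-inden-1-one
Product: 5 (3aR,7aR)-2,3,3a,4-tetrahydro-1H-indene-1,5(7aH)-dione
Conditions: Pd(OAc)2 (10 mol %), O2 (1 atm), DMSO, 60 °C
Reagents that add atoms: none
Why: Saegusa–Ito oxidation: palladation of the silyl enol ether at C5′ and β-hydride elimination, possible only toward C4′, place the C5′=C4′ enone regiospecifically under neutral conditions that should leave the cis ring fusion (C6, C7) intact.

Step 4
Reactants: 6 pentanoyl chloride; 7 (trimethylsilyl)diazomethane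
Product: 8 1-diazohexan-2-one
Conditions: MeCN–THF, 0 °C → rt
Reagents that add atoms: none
Why: Arndt–Eistert-type diazoketone synthesis: the diazo carbon is acylated by the acid chloride and chloride removes the silyl group; no stereocentre is formed.

Step 5
Reactants: 5 (3aR,7aR)-2,3,3a,4-tetrahydro-1H-indene-1,5(7aH)-dione; 8 1-diazohexan-2-one
Product: 9 (4aR,8aR)-5-hydroxy-6-pentanoyl-4a,7,8,8a-tetrahydronaphthalen-2(1H)-one (chelated enol of the ring A 2-pentanoylcyclohexanone)
Conditions: BF3·OEt2 (1.2 equiv), CH2Cl2, −78 → −20 °C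
Reagents that add atoms: none
Why: BF3 activates the saturated cyclopentanone carbonyl (C7a) of 5, the nucleophilic diazo carbon of 8 adds to it, and the β-oxido diazonium ion undergoes a 1,2-shift of C4 from C7a to the new carbon with loss of N2, so that the five-membered ring grows into ring A with C3a, already carrying the pentanoyl chain, inserted between C7a and C4; the product enolises to the chelated 2-acylcyclohexanone 9. The closest known reaction type is the Lewis-acid-promoted Tiffeneau–Demjanov-type homologation of cyclopentanones with diazoacetates. No ring is closed from an open chain: ring A arises by ring enlargement through a 1,2-carbon shift, formally the insertion of one carbon into the C7a–C4 bond. The only new stereocentre, C3a, is stereolabile and is erased by enolisation, while C6 and C7 are not involved. The step needs chemoselectivity for the saturated ketone over the conjugated C6′ ketone, secured by the much lower electrophilicity of the enone carbonyl, and migration of C4 instead of C7, secured by the preference of the less substituted, less hindered α-carbon to migrate. Low temperature limits acid-mediated enolisation toward C7.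

Step 6
Reactants: 9 (4aR,8aR)-5-hydroxy-6-pentanoyl-4a,7,8,8a-tetrahydronaphthalen-2(1H)-one
Product: 10 1-[(4aR,8aS)-1,6-bis(tert-butyldimethylsilyloxy)-3,4,4a,8a-tetrahydronaphthalen-2-yl]pentan-1-one
Conditions: LiN(iPr)2 (2.2 equiv), THF, −78 °C; TBSOTf (2.4 equiv), −78 → 0 °C
Reagents that add atoms: tert-butyldimethylsilyl trifluoromethanesulfonate, CC(C)(C)[Si](C)(C)OS(=O)(=O)C(F)(F)F
Why: Kinetic enolisation and O-silylation (silyl dienol ether formation): the first equivalent of base turns the enolised β-diketone into its lithium chelate, the second removes an α′ proton at C7′ of the enone, and silylation of both oxyanions gives the cross-conjugated 2-silyloxy-1,3-cyclohexadiene C7′=C6′(OTBS)–C5′=C4′ without touching C6 or C7.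

Step 7
Reactants: 11 hept-1-yn-3-ol (racemic)
Product: 12 1-bromohept-1-yn-3-ol (racemic)
Conditions: NBS, AgNO3 (10 mol %), acetone, rt
Reagents that add atoms: N-bromosuccinimide, O=C1CCC(=O)N1Br
Why: AgNO3-catalysed electrophilic bromination of the terminal alkyne through the silver acetylide; the carbinol centre is racemic and is removed in step 8.

Step 8
Reactants: 12 1-bromohept-1-yn-3-ol
Product: 13 1-bromohept-1-yn-3-one
Conditions: Dess–Martin periodinane, NaHCO3, CH2Cl2, 0 °C
Reagents that add atoms: none
Why: Dess–Martin oxidation of the propargylic alcohol to the ynone under buffered, non-nucleophilic conditions that spare the bromoalkyne.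

Step 9
Reactants: 10 1-[(4aR,8aS)-1,6-bis(tert-butyldimethylsilyloxy)-3,4,4a,8a-tetrahydronaphthalen-2-yl]pentan-1-one; 13 1-bromohept-1-yn-3-one
Product: 15 tricyclic C6′ ketone bearing the C7a′-bromo C3a′-pentanoyl bridge alkene (ring A as enolised 2-pentanoylcyclohexanone), via bis(silyl enol ether) cycloadduct 14 (not isolated)
Conditions: toluene, 60 °C; then 1 M HCl, THF, 0 °C → rt
Reagents that add atoms: none
Why: Normal-demand Diels–Alder reaction followed by enol ether hydrolysis: the diene terminus C7′ (largest HOMO coefficient) bonds to the bromine-bearing β-carbon of the ynone and C4′ to the acyl-bearing carbon, the dienophile adds to the diene face anti to ring A and so sets C7′ and C4′ relative to C6 and C7, 60 °C stays below retro-[4+2] loss of the ring A alkene (Alder–Rickert), and aqueous acid then unveils the C6′ ketone and the β-diketone.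

Step 10
Reactants: 15 tricyclic C6′ ketone
Product: 16 6′-epi alcohol (OH anti to the C7a′=C3a′ bridge)
Conditions: NaBH4, MeOH–CH2Cl2 (1:1), −78 °C
Reagents that add atoms: none
Why: Chemoselective borohydride reduction of the only saturated ketone (the β-diketone is an unreactive enolate, the bromoenone carbonyl is conjugated and hindered); hydride should add to the carbonyl face syn to the C7a′=C3a′ bridge because the other face is blocked by C5H2 of ring A, which gives the 6′-epi alcohol that step 11 inverts.

Step 11
Reactants: 16 6′-epi alcohol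
Product: 19 (6′S)-alcohol with C7a vinyl triflate and C7a′ bromide (OH syn to the C7a′=C3a′ bridge), via bis-triflate 17 (not isolated), via nitrite ester 18 (not isolated)
Conditions: Tf2O (2.4 equiv), 2,6-lutidine, CH2Cl2, −40 → 0 °C; then Bu4NNO2, MeCN, 0 °C → rt; aqueous work-up
Reagents that add atoms: trifluoromethanesulfonic anhydride, O=S(=O)(OS(=O)(=O)C(F)(F)F)C(F)(F)F; tetrabutylammonium nitrite, CCCC[N+](CCCC)(CCCC)CCCC.[O-]N=O
Why: Triflic anhydride converts the ring enol (endocyclic C7a=C3a, the preferred tautomer of a 2-acylcyclohexanone) into the vinyl triflate and the secondary alcohol into an alkyl triflate, and nitrite then displaces the alkyl triflate by SN2 from the open face (Lattrell–Dax inversion), the nitrite ester being hydrolysed on work-up to the alcohol with the C6′ configuration of the target; the vinyl triflate does not take part in SN2.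

Step 12
Reactants: 19 (6′S)-alcohol with C7a vinyl triflate and C7a′ bromide
Product: 20 CNP0289078.1, the (3Z,3′Z,6S,7R,4′R,6′S,7′S)-configured 6,7′:7,4′-linked dimer
Conditions: Pd(PPh3)4 (10 mol %), CO (5 bar), Et3N, MeCN, 70 °C
Reagents that add atoms: carbon monoxide, [C-]#[O+]
Why: Double palladium-catalysed carbonylative lactonisation: oxidative addition into the C7a–OTf and C7a′–Br bonds, CO insertion and intramolecular O-acylation of the neighbouring ketone enolates (5-exo-trig) form both butenolides, the (Z)-butylidene geometry being the thermodynamically preferred one; the C6′ hydroxyl cannot reach the acylpalladium (a bridged γ-lactone would result) and no stereocentre is touched.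

Compound list
1 | but-3-en-2-one | CC(=O)C=C | starting material
2 | 2-(triisopropylsilyloxy)buta-1,3-diene | C=CC(=C)O[Si](C(C)C)(C(C)C)C(C)C | intermediate
3 | cyclopent-2-en-1-one | O=C1CCC=C1 | starting material
4 | (3aR,7aS)-5-(triisopropylsilyloxy)-2,3,3a,4,7,7a-hexahydro-1H-inden-1-one (cis-fused) | O=C1CC[C@@H]2CC(O[Si](C(C)C)(C(C)C)C(C)C)=CC[C@H]12 | intermediate
5 | (3aR,7aR)-2,3,3a,4-tetrahydro-1H-indene-1,5(7aH)-dione (cis-fused) | O=C1CC[C@@H]2CC(=O)C=C[C@H]12 | intermediate
6 | pentanoyl chloride | CCCCC(Cl)=O | starting material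
7 | (trimethylsilyl)diazomethane | C[Si](C)(C)C=[N+]=[N-] | starting material
8 | 1-diazohexan-2-one | CCCCC(=O)C=[N+]=[N-] | intermediate
9 | (4aR,8aR)-5-hydroxy-6-pentanoyl-4a,7,8,8a-tetrahydronaphthalen-2(1H)-one (enol form; ring A now six-membered) | OC1=C(C(=O)CCCC)CC[C@@H]2CC(=O)C=C[C@H]12 | intermediate
10 | 1-[(4aR,8aS)-1,6-bis(tert-butyldimethylsilyloxy)-3,4,4a,8a-tetrahydronaphthalen-2-yl]pentan-1-one | CC(C)(C)[Si](C)(C)OC1=C(C(=O)CCCC)CC[C@@H]2C=C(O[Si](C)(C)C(C)(C)C)C=C[C@H]12 | intermediate
11 | hept-1-yn-3-ol (racemic) | CCCCC(O)C#C | starting material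
12 | 1-bromohept-1-yn-3-ol (racemic) | CCCCC(O)C#CBr | intermediate
13 | 1-bromohept-1-yn-3-one | CCCCC(=O)C#CBr | intermediate
14 | bicyclo[2.2.2]octadiene cycloadduct: C7a′–Br, C3a′–pentanoyl, C6′(OTBS)=C5′ enol ether, ring A as C7a–OTBS enol ether; ring A anti to the C7a′=C3a′ bridge | CC(C)(C)[Si](C)(C)OC2=C(C(=O)CCCC)CC[C@@H]1[C@H]3C(Br)=C(C(=O)CCCC)[C@H](C=C3O[Si](C)(C)C(C)(C)C)[C@H]21 | intermediate (not isolated)
15 | tricyclic C6′ ketone: C7a′–Br, C3a′–pentanoyl, ring A as enolised 2-pentanoylcyclohexanone (C7a–OH); C6, C7, C4′, C7′ as in 20 | OC2=C(C(=O)CCCC)CC[C@@H]1[C@H]3C(Br)=C(C(=O)CCCC)[C@H](CC3=O)[C@H]21 | intermediate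
16 | 6′-epi alcohol of 15 (OH anti to the C7a′=C3a′ bridge, syn to C5H2 of ring A) | OC2=C(C(=O)CCCC)CC[C@@H]1[C@H]3C(Br)=C(C(=O)CCCC)[C@H](C[C@H]3O)[C@H]21 | intermediate
17 | bis-triflate: C7a vinyl triflate and C6′ alkyl triflate (C6′ as in 16) | FC(F)(F)S(=O)(=O)OC2=C(C(=O)CCCC)CC[C@@H]1[C@H]3C(Br)=C(C(=O)CCCC)[C@H](C[C@H]3OS(=O)(=O)C(F)(F)F)[C@H]21 | intermediate (not isolated)
18 | C6′ nitrite ester (C6′ inverted) with C7a vinyl triflate | FC(F)(F)S(=O)(=O)OC2=C(C(=O)CCCC)CC[C@@H]1[C@H]3C(Br)=C(C(=O)CCCC)[C@H](C[C@@H]3ON=O)[C@H]21 | intermediate (not isolated)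
19 | (6′S)-alcohol (OH syn to the C7a′=C3a′ bridge) with C7a vinyl triflate, C3a pentanoyl, C7a′ bromide and C3a′ pentanoyl | FC(F)(F)S(=O)(=O)OC2=C(C(=O)CCCC)CC[C@@H]1[C@H]3C(Br)=C(C(=O)CCCC)[C@H](C[C@@H]3O)[C@H]21 | intermediate
20 | CNP0289078.1: (3Z,3′Z,6S,7R,4′R,6′S,7′S)-3,3′-dibutylidene-6′-hydroxy 6,7′:7,4′-linked phthalide dimer (ring A 4,5,6,7-tetrahydro; bridged unit 4′,5′,6′,7′-tetrahydro) | CCC/C=C1\OC(=O)C2=C1CC[C@@H]1[C@H]3C4=C(/C(=C/CCC)OC4=O)[C@H](C[C@@H]3O)[C@H]21 | target

Total step count: 12. Longest linear sequence: 9 steps (1, 2, 3, 5, 6, 9, 10, 11, 12).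

Steps most likely to fail

Step 5. The acceptor-stabilised diazoketone may add too slowly to the BF3-bound cyclopentanone. Lewis-acid-mediated enolisation toward C7 with migration of the enone double bond, or migration of C7 instead of C4, could then take over. Fallback, setting out from 5 and coming back at 9: the ring enlargement is run with the more nucleophilic tert-butyl diazoacetate (BF3·OEt2, CH2Cl2, −78 °C) to give tert-butyl (4aR,8aR)-1-hydroxy-6-oxo-3,4,4a,5,6,8a-hexahydronaphthalene-2-carboxylate F1. C-acylation of its magnesium enolate with 6 (MgCl2, pyridine, CH2Cl2) gives tert-butyl (4aR,8aR)-1,6-dioxo-2-pentanoyl-1,2,3,4,4a,5,6,8a-octahydronaphthalene-2-carboxylate F2 (both C2 epimers). TFA in CH2Cl2 then cleaves the tert-butyl ester with decarboxylation to 9.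

Step 11. Participation of the C7a′=C3a′ π bond or E2 elimination may compete with direct SN2 at the hindered C6′ triflate, and nitrite may add to the vinylogous acyl triflate. Fallback, setting out from 16 and coming back at 19: selective enol triflation with PhNTf2 and Et3N (CH2Cl2, 0 °C) gives the C7a vinyl triflate 6′-epi alcohol F3. A Mitsunobu reaction (ClCH2CO2H, PPh3, DIAD, toluene) gives the inverted C6′ chloroacetate F4. Thiourea and NaHCO3 in EtOH then remove the chloroacetyl group to give 19.

Step 12. C-acylation of the ketone enolates (to cyclopentenediones) or carbonylation at only one of the two sites may compete with the double O-acylation. Fallback, setting out from 19 and coming back at 20: double methoxycarbonylation (Pd(OAc)2, 1,3-bis(diphenylphosphino)propane, CO, MeOH, Et3N, DMF, 70 °C) gives the bis(methyl ester) diketone F5. LiOH in THF–H2O gives the bis(keto acid) F6. Acid-catalysed dehydrative enol-lactonisation of its hydroxy-lactone tautomers (TsOH, toluene, 80 °C) then gives 20.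

Further compounds
F1 | step 5 | tert-butyl (4aR,8aR)-1-hydroxy-6-oxo-3,4,4a,5,6,8a-hexahydronaphthalene-2-carboxylate (enol form) | OC1=C(C(=O)OC(C)(C)C)CC[C@@H]2CC(=O)C=C[C@H]12
F2 | step 5 | tert-butyl (4aR,8aR)-1,6-dioxo-2-pentanoyl-1,2,3,4,4a,5,6,8a-octahydronaphthalene-2-carboxylate (both C2 epimers) | O=C1C(C(=O)CCCC)(C(=O)OC(C)(C)C)CC[C@@H]2CC(=O)C=C[C@H]12
F3 | step 11 | C7a vinyl triflate 6′-epi alcohol (C7a′ bromide, both pentanoyl groups in place) | FC(F)(F)S(=O)(=O)OC2=C(C(=O)CCCC)CC[C@@H]1[C@H]3C(Br)=C(C(=O)CCCC)[C@H](C[C@H]3O)[C@H]21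
F4 | step 11 | inverted C6′ chloroacetate of F3 | FC(F)(F)S(=O)(=O)OC2=C(C(=O)CCCC)CC[C@@H]1[C@H]3C(Br)=C(C(=O)CCCC)[C@H](C[C@@H]3OC(=O)CCl)[C@H]21
F5 | step 12 | bis(methyl ester) diketone (CO2Me at C7a and C7a′, pentanoyl at C3a and C3a′, 6′-OH) | COC(=O)C2=C(C(=O)CCCC)CC[C@@H]1[C@H]3C(C(=O)OC)=C(C(=O)CCCC)[C@H](C[C@@H]3O)[C@H]21
F6 | step 12 | bis(keto acid) (CO2H at C7a and C7a′, pentanoyl at C3a and C3a′, 6′-OH) | OC(=O)C2=C(C(=O)CCCC)CC[C@@H]1[C@H]3C(C(=O)O)=C(C(=O)CCCC)[C@H](C[C@@H]3O)[C@H]21
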